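Its constants belong to no real substance.

Millimoles per litre are the scale for these flasks, and the length to find on it is the level where two routes of the starting material cross.

| setting | maple | larch | elm | oak |
|---|---|---|---|---|
| starting material | 5.0 mM | 5.0 mM | 5.0 mM | 5.0 mM |
| reagent | 9.00 mM | 9.00 mM | 9.00 mM | 9.00 mM |
| second substrate | 1.00 mM | 1.00 mM | 1.00 mM | 1.00 mM |
| temperature | 20 °C | −40 °C | 0 °C | −20 °C |
| time | 20 s | 20 s | 20 s | 20 s |

    starting material + reagent → target (k1 = 16 L mol⁻¹ s⁻¹, Ea1 = 43.0 kJ mol⁻¹)
    second substrate + reagent → second product (k2 = 250 L mol⁻¹ s⁻¹, Ea2 = 41.0 kJ mol⁻¹)
    starting material + second substrate → cross product (k3 = 130 L mol⁻¹ s⁻¹, Ea3 = 48.0 kJ mol⁻¹)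
    2 starting material → self-condensation product (k4 = 120 L mol⁻¹ s⁻¹, Ea4 = 39.0 kJ mol⁻¹)
    target ⇌ isomer of the product (K5 = 0.36, k5 = 0.0036 s⁻¹, Ea5 = 74.0 kJ mol⁻¹, ΔH5 = −15.0 kJ mol⁻¹)
    (constants at 20 °C)

- percentages count the starting material that a species holds: one self-condensation product counts as two
- where a step has two of a species, its rate is k times that concentration squared, and two are used at each turn
- constants are those at 20 °C; use the activation energies and enthalpies for any other temperature

- which flask leads in amount of target, in percent of the starting material charged ("all alike" within 1.5 percentage points) (maple / larch / elm / oak / all alike)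
- how much target is there at the end, in percent of the starting material charged: maple
- how much target is there at the end, in percent of the starting material charged: larch
- how much target is there at the end, in percent of the starting material charged: elm
- how much target is there at the end, in percent of the starting material charged: oak

Let a be the starting material concentration, c its charge, b the reagent concentration, kR the constant of step one and kS that of self-condensation. Held at fixed b, the target route is pseudo-first-order with s = kR b, and the rate integrates in closed form:

da/dt = −s a − 2 kS a a

Which b? The full charge gives m = 0.600 mM in maple. But the second substrate meets the reagent at 2.25 s⁻¹, faster than s, so in maple I subtract its charge first and take b = 8.00 mM.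

m = kR b / (2 kS) = 0.533 mM for maple

This m, the crossover concentration, is the level of starting material at which both routes consume it equally. Above m self-condensation leads, and below m the target route leads. With it:

a(t) = m / [(1 + m/c) e^(st) − 1]

target = m ln[(m + c)/(m + a)]

For maple, s = 0.128 s⁻¹, so a = 0.0401 mM at the end, and target is 24.2 % of the charge.

Objection: the second substrate also takes starting material. Held at the starting rates of maple, it takes 0.224 mM of starting material, but the logarithm damps that to 0.432 % of the charge, so I drop it.

Objection: target itself uses reagent, 1.21 mM in maple, so b sinks and my figure leans high.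

Objection: the isomer. Forward, k5 t comes to 7.20 % in maple, reckoned as if all the target stood for the whole time, and that estimate leaves 22.4 %. I commit to that for maple. Step five slows by a factor 2500 from maple to larch, and k5 t comes to 0.780 % in elm, so I drop it in elm, oak and larch.

Cooling moves m and s differently, and I keep b = 8.00 mM in elm, oak and larch. Each takes the Arrhenius factor of its own energy: m that of Ea1 − Ea4, s that of Ea1.

elm: m = 0.473 mM, s = 0.0352 s⁻¹, target 17.5 %

oak: m = 0.412 mM, s = 0.00788 s⁻¹, target 8.39 %

larch: m = 0.350 mM, s = 0.00137 s⁻¹, target 2.28 %

In larch, k2 cB t comes to 0.593, so the second substrate is slow there, my b is too low, and that figure leans low. My reckoning puts maple first.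

The forecast gives maple as leader, with 23 % for maple, 17 % for elm, 8.2 % for oak and 2.5 % for larch, on the ground that “the cold flasks simply don't get far”.

The flasks give 22.1 % of target in maple, 16.9 % in elm, 8.49 % in oak and 2.47 % in larch, so maple leads. Maple has 0.97 % of its starting material left at 20.0 s. Carried to full conversion, the m of maple gives target plus isomer as (m/c) ln(1 + c/m) = 25.0 %. At 200 s maple holds 18.3 % of target and 5.96 % of isomer.

For the neighbour flask like maple kept at −5 °C, m = 0.458 mM and s = 0.0247 s⁻¹, which give 15.2 % of target. That neighbour flask gives 14.8 %, with 11.6 % of its starting material left.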